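**Plan**

1. Locants (germacranolide numbering): C12 lactone C=O, C11=C13H2, C6 lactone O–CH, C5 ring CH2, C4(Me)=C3, C2 ketone, C1 CH2, C10 CHMe, C9 CH–O-ester, C8 CH–OH, C7 ring fusion. The retrosynthesis cuts the C9 ester C–O bond first, then in one event the lactone O–C6 bond and the ring bond C4–C5, then C2–C3, C11=C13, C7–C6, C10–CH3 and the olefins C11=C7 and C1=C10, back to a four-carbon diol.
2. Feature used: in the seco acid C5 and C6 are the two carbons of a vinyl group on C7. C6 is γ to the C12 carboxyl and C5 is the atom that must bond to the enone β-carbon C4, so one 1,2-difunctionalisation of this alkene (O on C6, C4 on C5) closes the γ-lactone and the ten-membered carbocycle together.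
3. Forward: the chain C2–C1–C10–C9–C8–C7 is grown from both ends of 2,3-O-isopropylidene-D-threitol; a temporary γ-lactone (O9–C2) tells the C8 and C9 hydroxyls apart; the ynone is turned into the (Z)-β-iodoenone; the lactone and the ten-membered ring then form in the key step; ester and desilylation come last.
4. Stereochemistry: C8 and C9 are bought (D-threitol). C10 and C7 come from two cuprate additions anti to the dioxolane oxygens. C6 is relayed from C7 in the key step. The 3Z olefin comes from anti hydroiodination of the ynone and is carried through with retention. The epoxide comes from asymmetric epoxidation of angelyl alcohol.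

Key step: step 15

Remark: compound 1, angelic acid (27) and all reagents named are taken as commercial; metal alkoxides and chelates that are only protonated on aqueous work-up are not numbered; 12 and 13 are mixtures of epimers at C11, a centre that becomes sp2 in step 7.

**Route**

Step 1
Reactants: 1 (4R,5R)-2,2-dimethyl-1,3-dioxolane-4,5-dimethanol
Product: 3 [(4R,5R)-5-({[tert-butyl(dimethyl)silyl]oxy}methyl)-2,2-dimethyl-1,3-dioxolan-4-yl]methanol, via monosodium alkoxide 2 (not isolated)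
Conditions: NaH (1.0 equiv), THF, 0 °C; then TBSCl (1.0 equiv), 0 °C to rt
Reagents that add atoms: tert-butyldimethylsilyl chloride, CC(C)(C)[Si](C)(C)Cl
Why: Single deprotonation of the C2-symmetric diol and O-silylation of the alkoxide should give the mono-ether, the two hydroxymethyl groups being equivalent, and no stereocentre is touched.

Step 2
Reactants: 3 mono-silyl ether
Product: 5 ethyl (2E)-3-[(4R,5R)-5-({[tert-butyl(dimethyl)silyl]oxy}methyl)-2,2-dimethyl-1,3-dioxolan-4-yl]prop-2-enoate, via aldehyde 4 (not isolated)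
Conditions: IBX, DMSO, rt; then Ph3P=CHCO2Et, rt
Reagents that add atoms: ethyl (triphenylphosphoranylidene)acetate, CCOC(=O)C=P(c1ccccc1)(c1ccccc1)c1ccccc1
Why: IBX oxidation and capture of the labile α-alkoxy aldehyde in the same flask by the stabilised ylide (Wittig olefination) should give the (E)-enoate (C2, C1=C10) without epimerisation at C9.

Step 3
Reactants: 5 ethyl enoate
Product: 7 ethyl (3R)-3-[(4R,5R)-5-({[tert-butyl(dimethyl)silyl]oxy}methyl)-2,2-dimethyl-1,3-dioxolan-4-yl]butanoate, via silyl ketene acetal 6 (not isolated)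
Conditions: MeLi, CuBr·SMe2, Et2O, 0 °C; then 5, TMSCl, THF, −78 °C; aq. NH4Cl
Reagents that add atoms: lithium dimethylcuprate (made from MeLi and CuBr·SMe2), [Li+].C[Cu-]C
Why: The TMSCl-accelerated 1,4-addition of the Gilman cuprate should take place anti to the γ-oxygen of the trans-dioxolane (substrate control known for γ-alkoxy (E)-enoates), which sets C10 in the 9,10-anti sense, and the ketene acetal is hydrolysed on work-up.

Step 4
Reactants: 7 β-methyl ester
Product: 8 ethyl (3R)-3-[(4R,5R)-5-(hydroxymethyl)-2,2-dimethyl-1,3-dioxolan-4-yl]butanoate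
Conditions: TBAF, THF, 0 °C
Reagents that add atoms: none
Why: Fluoride cleaves the primary silyl ether, while the ester and the acetonide are inert under these conditions.

Step 5
Reactants: 8 primary alcohol
Product: 10 tert-butyl (2E)-3-{(4R,5R)-5-[(2R)-4-ethoxy-4-oxobutan-2-yl]-2,2-dimethyl-1,3-dioxolan-4-yl}prop-2-enoate, via aldehyde 9 (not isolated)
Conditions: IBX, DMSO, rt; then Ph3P=CHCO2t-Bu, rt
Reagents that add atoms: tert-butyl (triphenylphosphoranylidene)acetate, CC(C)(C)OC(=O)C=P(c1ccccc1)(c1ccccc1)c1ccccc1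
Why: The same oxidation/Wittig olefination should give the (E)-tert-butyl enoate (C12, C11=C7), the bulky ester being chosen to resist later nucleophiles and to be cleaved without hydrolysis.

Step 6
Reactants: 10 tert-butyl enoate
Product: 12 tert-butyl (3R)-2-[(dimethylamino)methyl]-3-{(4R,5R)-5-[(2R)-4-ethoxy-4-oxobutan-2-yl]-2,2-dimethyl-1,3-dioxolan-4-yl}pent-4-enoate (C2 epimers), via silyl ketene acetal 11 (not isolated)
Conditions: CH2=CHMgBr, CuBr·SMe2, THF, −40 °C; then 10, TMSCl, −78 °C; then CH2=NMe2+ I−, CH2Cl2, −78 °C to rt; aq. NaHCO3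
Reagents that add atoms: bromomagnesium divinylcuprate (made from vinylmagnesium bromide and CuBr·SMe2), C=C[Cu-]C=C.[Mg+]Br; N,N-dimethylmethyleneiminium iodide (Eschenmoser's salt), C=[N+](C)C.[I-]
Why: The vinyl cuprate should again add anti to the γ-oxygen (now O8), which sets C7 with the configuration of the target and brings in C6 and C5, and the regiodefined ketene acetal is aminomethylated at C11 by the iminium salt (Mukaiyama–Mannich reaction) without enolising the ethyl ester.

Step 7
Reactants: 12 Mannich base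
Product: 14 tert-butyl (3R)-3-{(4R,5R)-5-[(2R)-4-ethoxy-4-oxobutan-2-yl]-2,2-dimethyl-1,3-dioxolan-4-yl}-2-methylidenepent-4-enoate, via ammonium iodide 13 (not isolated)
Conditions: MeI, CH2Cl2/MeOH, rt; then aq. NaHCO3, rt
Reagents that add atoms: none
Why: N-Methylation and mild base-induced β-elimination of trimethylamine (Hofmann-type elimination) should unveil the C11=C13 methylene group, and both C11 epimers converge.

Step 8
Reactants: 14 α-methylene ester
Product: 16 tert-butyl (3R)-3-{(R)-hydroxy[(2R,3R)-3-methyl-5-oxooxolan-2-yl]methyl}-2-methylidenepent-4-enoate, via diol 15 (not isolated)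
Conditions: AcOH/H2O (4:1), 50 °C; then PPTS (cat.), PhMe, 60 °C
Reagents that add atoms: none
Why: Acid hydrolysis of the acetonide frees both hydroxyls and the C9 hydroxyl, γ to the ethyl ester, should lactonise, so that only the C8 hydroxyl stays free (a temporary ring differentiates the diol), while the hindered tert-butyl acrylate should not lactonise.

Step 9
Reactants: 16 hydroxy lactone
Product: 17 tert-butyl (3R)-3-{(R)-{[tert-butyl(dimethyl)silyl]oxy}[(2R,3R)-3-methyl-5-oxooxolan-2-yl]methyl}-2-methylidenepent-4-enoate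
Conditions: TBSOTf, 2,6-lutidine, CH2Cl2, −78 to 0 °C
Reagents that add atoms: tert-butyldimethylsilyl triflate, CC(C)(C)[Si](C)(C)OS(=O)(=O)C(F)(F)F
Why: Silylation of the remaining secondary alcohol with the silyl triflate protects C8–OH for the rest of the route.

Step 10
Reactants: 17 silylated lactone
Product: 18 tert-butyl (3R,4R,5R,6R)-4-{[tert-butyl(dimethyl)silyl]oxy}-3-ethenyl-5-hydroxy-8-[methoxy(methyl)amino]-6-methyl-2-methylidene-8-oxooctanoate
Conditions: MeNH(OMe)·HCl, i-PrMgCl, THF, −20 °C; aq. NH4Cl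
Reagents that add atoms: N,O-dimethylhydroxylamine hydrochloride, CNOC.Cl
Why: Aminolysis of the γ-lactone by the magnesium amide (Weinreb amide formation) reopens the temporary ring, frees the C9 hydroxyl and makes C2 an acylating centre, the tert-butyl ester being too hindered to react and the low temperature disfavouring silyl migration.

Step 11
Reactants: 18 hydroxy Weinreb amide
Product: 19 tert-butyl (3R,4R,5R,6R)-4-{[tert-butyl(dimethyl)silyl]oxy}-3-ethenyl-8-[methoxy(methyl)amino]-6-methyl-2-methylidene-8-oxo-5-[(triethylsilyl)oxy]octanoate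
Conditions: TESOTf, 2,6-lutidine, CH2Cl2, −78 °C
Reagents that add atoms: triethylsilyl triflate, CC[Si](CC)(CC)OS(=O)(=O)C(F)(F)F
Why: Immediate silylation of the γ-hydroxy amide prevents relactonisation and gives a C9 ether that can later be removed in the presence of the C8 tert-butyldimethylsilyl ether.

Step 12
Reactants: 19 Weinreb amide
Product: 20 tert-butyl (3R,4R,5R,6R)-4-{[tert-butyl(dimethyl)silyl]oxy}-3-ethenyl-6-methyl-2-methylidene-8-oxo-5-[(triethylsilyl)oxy]undec-9-ynoate
Conditions: CH3C≡CMgBr, THF, 0 °C; aq. NH4Cl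
Reagents that add atoms: 1-propynylmagnesium bromide, CC#C[Mg]Br
Why: Addition of the alkynyl Grignard reagent to the Weinreb amide stops at the ketone (Weinreb ketone synthesis) and brings in C3, C4 and the C4 methyl as an ynone.

Step 13
Reactants: 20 ynone
Product: 21 tert-butyl (3R,4R,5R,6R,9Z)-4-{[tert-butyl(dimethyl)silyl]oxy}-3-ethenyl-10-iodo-6-methyl-2-methylidene-8-oxo-5-[(triethylsilyl)oxy]undec-9-enoate
Conditions: NaI, AcOH, MeCN, rt
Reagents that add atoms: sodium iodide, [Na+].[I-]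
Why: Conjugate addition of iodide to the ynone and protonation of the allenolate (anti hydroiodination) should give the (Z)-β-iodoenone, which fixes the cis geometry of the future C3=C4 ring olefin.

Step 14
Reactants: 21 (Z)-iodoenone tert-butyl ester
Product: 23 (3R,4R,5R,6R,9Z)-4-{[tert-butyl(dimethyl)silyl]oxy}-3-ethenyl-10-iodo-6-methyl-2-methylidene-8-oxo-5-[(triethylsilyl)oxy]undec-9-enoic acid, via trimethylsilyl ester 22 (not isolated)
Conditions: TMSOTf, 2,6-lutidine, CH2Cl2, 0 °C; then pH 5 buffer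
Reagents that add atoms: none
Why: Silyl triflate-mediated cleavage of the tert-butyl ester with loss of isobutene, and hydrolysis of the silyl ester on work-up, should free the acid without touching the silyl ethers or the iodoenone.

Step 15
Reactants: 23 seco acid
Product: 25 (3Z,6R,7S,8R,9R,10R)-8-{[tert-butyl(dimethyl)silyl]oxy}-2-oxo-9-[(triethylsilyl)oxy]germacra-3,11(13)-dien-12,6-olide, via caesium carboxylate 24 (not isolated)
Conditions: Cs2CO3, Pd2(dba)3 (5 mol%), DPEphos (12 mol%), 1,4-dioxane (0.002 M, slow addition), 90 °C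
Reagents that add atoms: none
Why: Proposed new method: oxidative addition of zerovalent palladium into the C4–I bond of carboxylate 24, with retention of the Z geometry, should give an alkenylpalladium carboxylate whose Pd–O bond adds syn across the C5=C6 vinyl group (O to C6, Pd to C5), and C(sp3)–C(sp2) reductive elimination then joins C5 to C4. The closest known reaction type is the palladium-catalysed carboetherification and carboamination of γ-hydroxy- and γ-aminoalkenes with aryl or alkenyl halides, here extended to a carboxylate nucleophile and a macrocyclic tether, together with macrocyclising Heck reactions of alkenyl iodides. The γ-lactone closes in the 5-exo-trig mode by formation of the O–C6 bond, and the ten-membered carbocycle closes by reductive elimination from an eleven-membered palladacycle (Pd, C5 to C10, C1 to C4). The new stereocentre C6 is controlled by C7: in the cyclic oxypalladation transition state the C7–C8 bond lies pseudo-equatorial, which places H6 anti to H7 (trans-fused lactone), and the Z enone geometry is carried over from 21. The step needs oxypalladation to outrun carbopalladation of either olefin and β-hydride elimination; the palladium-bound carboxylate can reach only the C5=C6 vinyl group (the C11=C13 acrylate cannot be attacked by its own carboxylate), the wide-bite-angle diphosphine favours reductive elimination, the C9 hydroxyl is silylated so that no tetrahydrofuran can form, and high dilution suppresses oligomers. Should Heck-type carbopalladation at C5 intervene, the resulting 3,5-dienone carboxylate can still close the same O–C6 bond by 1,6-conjugate addition.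

Step 16
Reactants: 25 bis-silylated lactone
Product: 26 (3Z,6R,7S,8R,9R,10R)-8-{[tert-butyl(dimethyl)silyl]oxy}-9-hydroxy-2-oxogermacra-3,11(13)-dien-12,6-olide
Conditions: PPTS (cat.), MeOH/CH2Cl2, 0 °C
Reagents that add atoms: none
Why: The triethylsilyl ether is far more acid-labile than the tert-butyldimethylsilyl ether, so mild acid-catalysed methanolysis should free only C9–OH.

Step 17
Reactants: 27 (Z)-2-methylbut-2-enoic acid (angelic acid)
Product: 28 (Z)-2-methylbut-2-en-1-ol
Conditions: LiAlH4, Et2O, 0 °C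
Reagents that add atoms: none
Why: Hydride reduction of the acid gives the allylic alcohol, and the Z geometry is retained at low temperature.

Step 18
Reactants: 28 (Z)-2-methylbut-2-en-1-ol
Product: 29 [(2S,3R)-2,3-dimethyloxiran-2-yl]methanol
Conditions: Ti(OiPr)4 (cat.), L-(+)-diisopropyl tartrate (cat.), t-BuOOH, 4 Å MS, CH2Cl2, −20 °C
Reagents that add atoms: tert-butyl hydroperoxide, CC(C)(C)OO
Why: Sharpless asymmetric epoxidation with the L-(+)-tartrate ligand should deliver oxygen to the face of the (Z)-allylic alcohol that gives the (2S,3R)-epoxy alcohol (catalyst control), which sets both epoxide stereocentres.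

Step 19
Reactants: 29 epoxy alcohol
Product: 31 (2R,3R)-2,3-dimethyloxirane-2-carboxylic acid, via epoxy aldehyde 30 (not isolated)
Conditions: RuCl3·3H2O (cat.), NaIO4, MeCN/EtOAc/H2O, 0 °C to rt
Reagents that add atoms: water, O
Why: RuO4 generated from RuCl3 and periodate oxidises the primary alcohol through the aldehyde hydrate to the acid without opening the epoxide, the new carboxyl oxygen coming from water.

Step 20
Reactants: 26 C9 alcohol; 31 epoxy acid
Product: 33 8-O-tert-butyldimethylsilyl vicolide D, via mixed anhydride 32 (not isolated)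
Conditions: 31, 2,4,6-trichlorobenzoyl chloride, Et3N, THF, rt; then 26, DMAP, PhMe, 40 °C
Reagents that add atoms: none
Why: Yamaguchi esterification through the mixed anhydride and DMAP should acylate the hindered C9 hydroxyl with retention at every stereocentre.

Step 21
Reactants: 33 silyl ether
Product: 34 Vicolide D
Conditions: HF·pyridine, pyridine/THF, 0 °C to rt
Reagents that add atoms: none
Why: Buffered HF·pyridine removes the silyl ether under non-basic conditions that should spare the epoxy ester, the α-methylene lactone and the enone and disfavour acyl migration from O9 to O8.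

**Compound list**

1 | (4R,5R)-2,2-dimethyl-1,3-dioxolane-4,5-dimethanol (2,3-O-isopropylidene-D-threitol) | OC[C@H]1OC(C)(C)O[C@@H]1CO | starting material
2 | monosodium alkoxide of 1 | OC[C@H]1OC(C)(C)O[C@@H]1C[O-].[Na+] | intermediate
3 | [(4R,5R)-5-({[tert-butyl(dimethyl)silyl]oxy}methyl)-2,2-dimethyl-1,3-dioxolan-4-yl]methanol | OC[C@H]1OC(C)(C)O[C@@H]1CO[Si](C)(C)C(C)(C)C | intermediate
4 | (4S,5R)-5-({[tert-butyl(dimethyl)silyl]oxy}methyl)-2,2-dimethyl-1,3-dioxolane-4-carbaldehyde | O=C[C@H]1OC(C)(C)O[C@@H]1CO[Si](C)(C)C(C)(C)C | intermediate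
5 | ethyl (2E)-3-[(4R,5R)-5-({[tert-butyl(dimethyl)silyl]oxy}methyl)-2,2-dimethyl-1,3-dioxolan-4-yl]prop-2-enoate | CCOC(=O)/C=C/[C@H]1OC(C)(C)O[C@@H]1CO[Si](C)(C)C(C)(C)C | intermediate
6 | ethyl trimethylsilyl ketene acetal of 7 (C10 as in 7) | CCOC(O[Si](C)(C)C)=C[C@@H](C)[C@H]1OC(C)(C)O[C@@H]1CO[Si](C)(C)C(C)(C)C | intermediate
7 | ethyl (3R)-3-[(4R,5R)-5-({[tert-butyl(dimethyl)silyl]oxy}methyl)-2,2-dimethyl-1,3-dioxolan-4-yl]butanoate | CCOC(=O)C[C@@H](C)[C@H]1OC(C)(C)O[C@@H]1CO[Si](C)(C)C(C)(C)C | intermediate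
8 | ethyl (3R)-3-[(4R,5R)-5-(hydroxymethyl)-2,2-dimethyl-1,3-dioxolan-4-yl]butanoate | CCOC(=O)C[C@@H](C)[C@H]1OC(C)(C)O[C@@H]1CO | intermediate
9 | ethyl (3R)-3-[(4R,5S)-5-formyl-2,2-dimethyl-1,3-dioxolan-4-yl]butanoate | CCOC(=O)C[C@@H](C)[C@H]1OC(C)(C)O[C@@H]1C=O | intermediate
10 | tert-butyl (2E)-3-{(4R,5R)-5-[(2R)-4-ethoxy-4-oxobutan-2-yl]-2,2-dimethyl-1,3-dioxolan-4-yl}prop-2-enoate | CCOC(=O)C[C@@H](C)[C@H]1OC(C)(C)O[C@@H]1/C=C/C(=O)OC(C)(C)C | intermediate
11 | tert-butyl trimethylsilyl ketene acetal of the vinyl adduct of 10 (C7 as in 14) | CCOC(=O)C[C@@H](C)[C@H]1OC(C)(C)O[C@@H]1[C@@H](C=C(O[Si](C)(C)C)OC(C)(C)C)C=C | intermediate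
12 | tert-butyl (3R)-2-[(dimethylamino)methyl]-3-{(4R,5R)-5-[(2R)-4-ethoxy-4-oxobutan-2-yl]-2,2-dimethyl-1,3-dioxolan-4-yl}pent-4-enoate (C2 epimers) | CCOC(=O)C[C@@H](C)[C@H]1OC(C)(C)O[C@@H]1[C@@H](C(CN(C)C)C(=O)OC(C)(C)C)C=C | intermediate
13 | trimethylammonium iodide of 12 (C2 epimers) | CCOC(=O)C[C@@H](C)[C@H]1OC(C)(C)O[C@@H]1[C@@H](C(C[N+](C)(C)C)C(=O)OC(C)(C)C)C=C.[I-] | intermediate
14 | tert-butyl (3R)-3-{(4R,5R)-5-[(2R)-4-ethoxy-4-oxobutan-2-yl]-2,2-dimethyl-1,3-dioxolan-4-yl}-2-methylidenepent-4-enoate | CCOC(=O)C[C@@H](C)[C@H]1OC(C)(C)O[C@@H]1[C@@H](C(=C)C(=O)OC(C)(C)C)C=C | intermediate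
15 | 1-tert-butyl 8-ethyl (3R,4R,5R,6R)-3-ethenyl-4,5-dihydroxy-6-methyl-2-methylideneoctanedioate | CCOC(=O)C[C@@H](C)[C@@H](O)[C@H](O)[C@@H](C(=C)C(=O)OC(C)(C)C)C=C | intermediate
16 | tert-butyl (3R)-3-{(R)-hydroxy[(2R,3R)-3-methyl-5-oxooxolan-2-yl]methyl}-2-methylidenepent-4-enoate | O=C1C[C@@H](C)[C@@H](O1)[C@H](O)[C@@H](C(=C)C(=O)OC(C)(C)C)C=C | intermediate
17 | tert-butyl (3R)-3-{(R)-{[tert-butyl(dimethyl)silyl]oxy}[(2R,3R)-3-methyl-5-oxooxolan-2-yl]methyl}-2-methylidenepent-4-enoate | O=C1C[C@@H](C)[C@@H](O1)[C@H](O[Si](C)(C)C(C)(C)C)[C@@H](C(=C)C(=O)OC(C)(C)C)C=C | intermediate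
18 | tert-butyl (3R,4R,5R,6R)-4-{[tert-butyl(dimethyl)silyl]oxy}-3-ethenyl-5-hydroxy-8-[methoxy(methyl)amino]-6-methyl-2-methylidene-8-oxooctanoate | CON(C)C(=O)C[C@@H](C)[C@@H](O)[C@H](O[Si](C)(C)C(C)(C)C)[C@@H](C(=C)C(=O)OC(C)(C)C)C=C | intermediate
19 | tert-butyl (3R,4R,5R,6R)-4-{[tert-butyl(dimethyl)silyl]oxy}-3-ethenyl-8-[methoxy(methyl)amino]-6-methyl-2-methylidene-8-oxo-5-[(triethylsilyl)oxy]octanoate | CON(C)C(=O)C[C@@H](C)[C@@H](O[Si](CC)(CC)CC)[C@H](O[Si](C)(C)C(C)(C)C)[C@@H](C(=C)C(=O)OC(C)(C)C)C=C | intermediate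
20 | tert-butyl (3R,4R,5R,6R)-4-{[tert-butyl(dimethyl)silyl]oxy}-3-ethenyl-6-methyl-2-methylidene-8-oxo-5-[(triethylsilyl)oxy]undec-9-ynoate | CC#CC(=O)C[C@@H](C)[C@@H](O[Si](CC)(CC)CC)[C@H](O[Si](C)(C)C(C)(C)C)[C@@H](C(=C)C(=O)OC(C)(C)C)C=C | intermediate
21 | tert-butyl (3R,4R,5R,6R,9Z)-4-{[tert-butyl(dimethyl)silyl]oxy}-3-ethenyl-10-iodo-6-methyl-2-methylidene-8-oxo-5-[(triethylsilyl)oxy]undec-9-enoate | C/C(I)=C/C(=O)C[C@@H](C)[C@@H](O[Si](CC)(CC)CC)[C@H](O[Si](C)(C)C(C)(C)C)[C@@H](C(=C)C(=O)OC(C)(C)C)C=C | intermediate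
22 | trimethylsilyl ester of 23 | C/C(I)=C/C(=O)C[C@@H](C)[C@@H](O[Si](CC)(CC)CC)[C@H](O[Si](C)(C)C(C)(C)C)[C@@H](C(=C)C(=O)O[Si](C)(C)C)C=C | intermediate
23 | (3R,4R,5R,6R,9Z)-4-{[tert-butyl(dimethyl)silyl]oxy}-3-ethenyl-10-iodo-6-methyl-2-methylidene-8-oxo-5-[(triethylsilyl)oxy]undec-9-enoic acid | C/C(I)=C/C(=O)C[C@@H](C)[C@@H](O[Si](CC)(CC)CC)[C@H](O[Si](C)(C)C(C)(C)C)[C@@H](C(=C)C(=O)O)C=C | intermediate
24 | caesium salt of 23 | C/C(I)=C/C(=O)C[C@@H](C)[C@@H](O[Si](CC)(CC)CC)[C@H](O[Si](C)(C)C(C)(C)C)[C@@H](C(=C)C(=O)[O-])C=C.[Cs+] | intermediate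
25 | (3Z,6R,7S,8R,9R,10R)-8-{[tert-butyl(dimethyl)silyl]oxy}-2-oxo-9-[(triethylsilyl)oxy]germacra-3,11(13)-dien-12,6-olide | C=C1C(=O)O[C@@H]2C/C(C)=C\C(=O)C[C@@H](C)[C@@H](O[Si](CC)(CC)CC)[C@H](O[Si](C)(C)C(C)(C)C)[C@@H]12 | intermediate
26 | (3Z,6R,7S,8R,9R,10R)-8-{[tert-butyl(dimethyl)silyl]oxy}-9-hydroxy-2-oxogermacra-3,11(13)-dien-12,6-olide | C=C1C(=O)O[C@@H]2C/C(C)=C\C(=O)C[C@@H](C)[C@@H](O)[C@H](O[Si](C)(C)C(C)(C)C)[C@@H]12 | intermediate
27 | (Z)-2-methylbut-2-enoic acid (angelic acid) | C/C=C(/C)C(=O)O | starting material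
28 | (Z)-2-methylbut-2-en-1-ol | C/C=C(/C)CO | intermediate
29 | [(2S,3R)-2,3-dimethyloxiran-2-yl]methanol | OC[C@]1(C)O[C@@H]1C | intermediate
30 | (2R,3R)-2,3-dimethyloxirane-2-carbaldehyde | O=C[C@]1(C)O[C@@H]1C | intermediate
31 | (2R,3R)-2,3-dimethyloxirane-2-carboxylic acid | OC(=O)[C@]1(C)O[C@@H]1C | intermediate
32 | (2R,3R)-2,3-dimethyloxirane-2-carboxylic 2,4,6-trichlorobenzoic anhydride | O=C(OC(=O)[C@]1(C)O[C@@H]1C)c1c(Cl)cc(Cl)cc1Cl | intermediate
33 | 8-O-tert-butyldimethylsilyl vicolide D ((3Z,6R,7S,8R,9R,10R)-8-silyloxy-9-[(2R,3R)-2,3-dimethyloxirane-2-carbonyloxy]-2-oxogermacra-3,11(13)-dien-12,6-olide) | C=C1C(=O)O[C@@H]2C/C(C)=C\C(=O)C[C@@H](C)[C@@H](OC(=O)[C@]3(C)O[C@@H]3C)[C@H](O[Si](C)(C)C(C)(C)C)[C@@H]12 | intermediate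
34 | Vicolide D ((3Z,6R,7R,8R,9R,10R)-9-[(2R,3R)-2,3-dimethyloxirane-2-carbonyloxy]-8-hydroxy-2-oxogermacra-3,11(13)-dien-12,6-olide) | C=C1C(=O)O[C@@H]2C/C(C)=C\C(=O)C[C@@H](C)[C@@H](OC(=O)[C@]3(C)O[C@@H]3C)[C@H](O)[C@@H]12 | target

**Step count and risks**

Total step count: 21. Longest linear sequence: 18 (steps 1 to 16, 20 and 21).

Steps most likely to fail:

Step 15. Carbopalladation of the C11=C13 acrylate or of the C5=C6 vinyl group followed by β-hydride elimination, or β-hydride elimination from the C5 alkylpalladium, may outrun the sequence of oxypalladation and reductive elimination, and oligomers may form. The fallback sets out from 23 and separates the two ring closures. Cross-metathesis of the C5=C6 vinyl group with vinylboronic acid pinacol ester (second-generation Hoveyda–Grubbs catalyst, CH2Cl2, 40 °C) should give the (E)-alkenylboronate acid F1. Intramolecular Suzuki–Miyaura coupling with the (Z)-iodoenone (Pd(dppf)Cl2, K3PO4, THF/H2O, high dilution) should close the ten-membered ring as the (3Z,5E)-dienone acid F2. Warming F2 with PPTS in toluene should close the lactone by 1,6-conjugate addition of the carboxylic acid to C6, which returns to the route at 25.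

Step 6. The cuprate may attack the hindered tert-butyl enoate with poor facial selectivity, and the ketene acetal may be captured incompletely by the iminium salt.

Step 13. The acid may cleave the triethylsilyl ether, and the iodoenone may isomerise from Z to E. The fallback sets out from 20 and avoids acid. Luche reduction (NaBH4, CeCl3·7H2O, MeOH, −78 °C) should give the propargylic alcohol F3. Hydroxyl-directed trans-hydroalumination with NaAlH2(OCH2CH2OMe)2 (THF, −20 °C) and iodinolysis with I2 should give the (Z)-3-iodoallylic alcohol F4, with iodine on C4 cis to C2. Dess–Martin oxidation returns to the route at 21.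

Further compounds
F1 | step 15 | (3R,4R,5R,6R,9Z)-4-{[tert-butyl(dimethyl)silyl]oxy}-10-iodo-6-methyl-2-methylidene-8-oxo-3-[(E)-2-(4,4,5,5-tetramethyl-1,3,2-dioxaborolan-2-yl)ethenyl]-5-[(triethylsilyl)oxy]undec-9-enoic acid | C/C(I)=C/C(=O)C[C@@H](C)[C@@H](O[Si](CC)(CC)CC)[C@H](O[Si](C)(C)C(C)(C)C)[C@@H](C(=C)C(=O)O)/C=C/B1OC(C)(C)C(C)(C)O1
F2 | step 15 | (3Z,5E)-8-{[tert-butyl(dimethyl)silyl]oxy}-2-oxo-9-[(triethylsilyl)oxy]germacra-3,5,11(13)-trien-12-oic acid (C7 to C10 as in 23) | C=C(C(=O)O)[C@H]1/C=C/C(C)=C\C(=O)C[C@@H](C)[C@@H](O[Si](CC)(CC)CC)[C@@H]1O[Si](C)(C)C(C)(C)C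
F3 | step 13 | tert-butyl (3R,4R,5R,6R)-4-{[tert-butyl(dimethyl)silyl]oxy}-3-ethenyl-8-hydroxy-6-methyl-2-methylidene-5-[(triethylsilyl)oxy]undec-9-ynoate (C8 epimers) | CC#CC(O)C[C@@H](C)[C@@H](O[Si](CC)(CC)CC)[C@H](O[Si](C)(C)C(C)(C)C)[C@@H](C(=C)C(=O)OC(C)(C)C)C=C
F4 | step 13 | tert-butyl (3R,4R,5R,6R,9Z)-4-{[tert-butyl(dimethyl)silyl]oxy}-3-ethenyl-8-hydroxy-10-iodo-6-methyl-2-methylidene-5-[(triethylsilyl)oxy]undec-9-enoate (C8 epimers) | C/C(I)=C/C(O)C[C@@H](C)[C@@H](O[Si](CC)(CC)CC)[C@H](O[Si](C)(C)C(C)(C)C)[C@@H](C(=C)C(=O)OC(C)(C)C)C=C
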